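The cyclohexane ring is opened at the bond between the ring CH2 and the ring CH that carries the side chain. With the ring oxirane read as its parent C(CH3)=CH alkene, this bond is the centre of a 1,5-diene ending in the exocyclic C=CH2. The key step is therefore a biomimetic (bisabolyl-type) cation–olefin cyclization: a tertiary allylic alcohol ionises and an internal allylsilane traps the allyl cation, closing the six-membered ring, fixing the ring CH stereocentre and placing both alkenes in one operation. The precursor is an acyclic D-tartrate-derived trans-dioxolane with a vinyl carbinol arm and a (trimethylsilyl)methyl allylic alcohol arm.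

Key step: step 8

Remark: compounds 4, 5, 10 and 11 are carried as mixtures of epimers at the tertiary carbinol carbon (written without configuration there), because this centre becomes sp2 in step 8; (−)-Ipc2B(allyl), angelic anhydride and both antipodes of the Shi ketone are taken as purchasable.

Step 1
Reactants: 1 dimethyl (4S,5S)-2,2-dimethyl-1,3-dioxolane-4,5-dicarboxylate (D-tartrate acetonide)
Product: 2 (4S,5S)-N4,N5-dimethoxy-N4,N5,2,2-tetramethyl-1,3-dioxolane-4,5-dicarboxamide
Conditions: MeNH(OMe)·HCl, i-PrMgCl, THF, −20 → 0 °C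
Reagents that add atoms: N,O-dimethylhydroxylamine hydrochloride, CNOC.Cl
Why: Magnesium-amide aminolysis of both esters (Weinreb amide formation) should leave the two dioxolane stereocentres untouched, their trans arrangement being also the thermodynamically preferred one.

Step 2
Reactants: 2 (4S,5S)-bis-Weinreb amide
Product: 3 (4S,5S)-5-acetyl-N-methoxy-N,2,2-trimethyl-1,3-dioxolane-4-carboxamide
Conditions: MeMgBr (1.05 equiv), THF, −78 → −20 °C; aq. NH4Cl
Reagents that add atoms: methylmagnesium bromide, C[Mg]Br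
Why: Grignard addition to a Weinreb amide stops at the chelated tetrahedral intermediate, so one equivalent should desymmetrise the C2-symmetric diamide to the mono-ketone, any diketone or recovered 2 being separable.

Step 3
Reactants: 3 keto Weinreb amide
Product: 4 (4S,5S)-5-(2-hydroxybut-3-en-2-yl)-N-methoxy-N,2,2-trimethyl-1,3-dioxolane-4-carboxamide
Conditions: CH2=CHMgBr (1.2 equiv), THF, −78 °C; aq. NH4Cl
Reagents that add atoms: vinylmagnesium bromide, C=C[Mg]Br
Why: Chemoselective Grignard 1,2-addition to the α-alkoxy ketone, far more electrophilic than the Weinreb amide at −78 °C, should give the tertiary vinyl carbinol, whose new centre needs no control because it is destroyed in step 8.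

Step 4
Reactants: 4 tertiary vinyl carbinol Weinreb amide
Product: 5 (4S,5S)-5-(2-hydroxybut-3-en-2-yl)-2,2-dimethyl-1,3-dioxolane-4-carbaldehyde
Conditions: i-Bu2AlH (2.5 equiv), THF, −78 °C; aq. potassium sodium tartrate
Reagents that add atoms: none
Why: Hydride reduction of a Weinreb amide stops at the aluminium hemiaminal and releases the α-alkoxy aldehyde only on work-up (the extra hydride is consumed by the tertiary alkoxide), and the aldehyde is used crude to avoid epimerisation.

Step 5
Reactants: 6 ethyl (triphenyl-λ5-phosphanylidene)acetate; 7 (iodomethyl)trimethylsilane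
Product: 9 ethyl 2-(triphenyl-λ5-phosphanylidene)-3-(trimethylsilyl)propanoate, via phosphonium iodide 8 (not isolated)
Conditions: MeCN, 80 °C; then aq. NaOH, CH2Cl2, 0 °C
Reagents that add atoms: none
Why: C-alkylation of the ester-stabilised ylide by the SN2-reactive α-silyl iodide, followed by deprotonation of the phosphonium salt, should give the α-(silylmethyl) ylide (ylide alkylation).

Step 6
Reactants: 5 hydroxy aldehyde; 9 α-(silylmethyl) ylide
Product: 10 ethyl (2Z)-3-[(4R,5S)-5-(2-hydroxybut-3-en-2-yl)-2,2-dimethyl-1,3-dioxolan-4-yl]-2-[(trimethylsilyl)methyl]prop-2-enoate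
Conditions: toluene, 60 °C
Reagents that add atoms: none
Why: Wittig olefination with an α-branched stabilised ylide should give the trisubstituted enoate with the ester trans to the dioxolane (Z by the sequence rule, since CH2Si outranks CO2Et), and any minor geometric isomer would converge in step 8.

Step 7
Reactants: 10 allylsilane enoate
Product: 11 (2Z)-3-[(4R,5S)-5-(2-hydroxybut-3-en-2-yl)-2,2-dimethyl-1,3-dioxolan-4-yl]-2-[(trimethylsilyl)methyl]prop-2-en-1-ol
Conditions: i-Bu2AlH (3.5 equiv), CH2Cl2, −78 °C; aq. potassium sodium tartrate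
Reagents that add atoms: none
Why: 1,2-Reduction of the conjugated ester (hydride reduction) removes the electron-withdrawing group from the allylsilane and so restores its full nucleophilicity before the ionisation step.

Step 8
Reactants: 11 allylsilane diol
Product: 12 2-[(3aR,4R,7aR)-2,2,7-trimethyl-3a,4,5,7a-tetrahydro-1,3-benzodioxol-4-yl]prop-2-en-1-ol
Conditions: Bi(OTf)3 (5 mol %), CH2Cl2, −40 → −10 °C; aq. NaHCO3
Reagents that add atoms: none
Why: Catalytic Bi(OTf)3 ionises the tertiary allylic alcohol to a linalyl-type allyl cation, the γ-carbon of the allylsilane attacks its CH2 terminus (anti-SE2′), and the β-silyl cation loses the silyl group to give the exocyclic methylene while the allyl unit collapses to the ring trisubstituted alkene. The closest known reaction type is the allylsilane-terminated cation–olefin cyclisation (intramolecular Hosomi–Sakurai allylation of an allylic alcohol), the laboratory counterpart of the neryl-to-bisabolyl ring closure. The cyclohexene ring closes 6-exo with respect to the allylsilane alkene and at the distal terminus of the allyl cation, so that all three allyl carbons become ring atoms (6-endo with respect to the cation), closure at the tertiary terminus being excluded as a strained four-membered ring. The new ring CH stereocentre is set by allylic 1,3-strain: the dioxolane C–H eclipses the cis CH2SiMe3 group, the tether brings the electrophile to the alkene face on the side of the other dioxolane carbon, and the new C–C bond forms anti to the dioxolane C–O, which places the 2-propenyl side chain trans (equatorial) to the adjacent ring oxygen. The step needs ionisation of the tertiary and not the primary allylic alcohol, and ring closure faster than proton loss, 1,2-hydride shift or protodesilylation; the greater ionisability of the tertiary allylic C–O bond, the pre-organisation of the two arms by the trans-dioxolane, the high nucleophilicity of the 2-alkyl allylsilane, reversible return of non-cyclising (transoid or O-trapped) species and low temperature should secure this. The carbinol configuration and the alkene geometry of 11 are immaterial, because all isomers pass through the same cation and obey the same 1,3-strain control.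

Step 9
Reactants: 12 bicyclic allylic alcohol
Product: 13 2-[(3aR,4R,7aR)-2,2,7-trimethyl-3a,4,5,7a-tetrahydro-1,3-benzodioxol-4-yl]prop-2-enal
Conditions: Dess–Martin periodinane, pyridine, CH2Cl2, 0 °C → rt
Reagents that add atoms: none
Why: Neutral Dess–Martin oxidation of the primary allylic alcohol should give the 2-substituted acrolein without epimerising the adjacent ring CH or moving the 1,1-disubstituted alkene.

Step 10
Reactants: 13 enal
Product: 14 (3S)-2-[(3aR,4R,7aR)-2,2,7-trimethyl-3a,4,5,7a-tetrahydro-1,3-benzodioxol-4-yl]hexa-1,5-dien-3-ol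
Conditions: (−)-Ipc2B(allyl) (1 M in pentane), Et2O, −78 °C; then NaOH, H2O2
Reagents that add atoms: (−)-B-allyldiisopinocampheylborane, C=CCB([C@H]1[C@H](C)[C@H]2C[C@@H](C1)C2(C)C)[C@H]1[C@H](C)[C@H]2C[C@@H](C1)C2(C)C
Why: Brown allylboration through a chair transition state under reagent control (Si-face attack by the reagent derived from (+)-α-pinene) should set the (S)-carbinol irrespective of the remote ring stereocentres.

Step 11
Reactants: 14 homoallylic alcohol acetonide; 15 angelic anhydride [(2Z)-2-methylbut-2-enoic anhydride]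
Product: 16 (3S)-2-[(3aR,4R,7aR)-2,2,7-trimethyl-3a,4,5,7a-tetrahydro-1,3-benzodioxol-4-yl]hexa-1,5-dien-3-yl (2Z)-2-methylbut-2-enoate
Conditions: LiN(SiMe3)2 (1.05 equiv), THF, −78 °C; then 15 (1.3 equiv), −78 → 0 °C; aq. NH4Cl
Reagents that add atoms: none
Why: O-Acylation of the lithium alkoxide by the symmetrical anhydride (alkoxide acylation) transfers one angeloyl group with retention at the carbinol carbon and, needing no nucleophilic amine catalyst, avoids the conjugate addition–elimination pathway that isomerises angelates to tiglates.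

Step 12
Reactants: 16 mono-angelate acetonide
Product: 17 (3S)-2-[(1R,5R,6R)-5,6-dihydroxy-4-methylcyclohex-3-en-1-yl]hexa-1,5-dien-3-yl (2Z)-2-methylbut-2-enoate
Conditions: AcOH/H2O (4:1), 40 °C
Reagents that add atoms: none
Why: Acid hydrolysis of the strained trans-fused acetonide (acetal hydrolysis) should free the ring diol under conditions too mild to ionise the allylic ester, cleave or isomerise the angelate, or hydrate the alkenes.

Step 13
Reactants: 17 diol mono-angelate; 15 angelic anhydride
Product: 18 (3S)-2-[(1R,5R,6R)-4-methyl-5,6-bis{[(2Z)-2-methylbut-2-enoyl]oxy}cyclohex-3-en-1-yl]hexa-1,5-dien-3-yl (2Z)-2-methylbut-2-enoate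
Conditions: LiN(SiMe3)2 (2.1 equiv), THF, −78 °C; then 15 (3 equiv), −78 → 0 °C; aq. NH4Cl
Reagents that add atoms: none
Why: Twofold alkoxide acylation of the trans-diol, each ring hydroxyl taking one angeloyl group from its own molecule of anhydride, should give the triester without angelate-to-tiglate isomerisation, the amide base being kept from excess so that the existing ester is not deprotonated at its γ-position and any acyl transfer among the three oxygens being degenerate because all end as angelates.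

Step 14
Reactants: 18 triangelate triene
Product: 19 (1S,2S,3R,4R,6S)-1-methyl-4-[(3S)-3-{[(2Z)-2-methylbut-2-enoyl]oxy}hexa-1,5-dien-2-yl]-7-oxabicyclo[4.1.0]heptane-2,3-diyl bis[(2Z)-2-methylbut-2-enoate]
Conditions: L-fructose-derived Shi ketone (enantiomer of the D-fructose-derived catalyst, 30 mol %), Oxone (2KHSO5·KHSO4·K2SO4), K2CO3, Bu4NHSO4, MeCN/CH2(OMe)2/aq. Na2B4O7 buffer, 0 °C
Reagents that add atoms: potassium peroxymonosulfate (active part of Oxone), [K+].[O-]S(=O)(=O)OO
Why: Shi epoxidation should select the only electron-rich trisubstituted alkene and, through the spiro transition state of the L-series catalyst, deliver oxygen to the ring face anti to the allylic ester, setting both oxirane carbons, while the 1,1-disubstituted, monosubstituted and conjugated alkenes react far more slowly.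

Step 15
Reactants: 19 ring epoxide with allyl terminus
Product: 20 (1S,2S,3R,4R,6S)-1-methyl-4-[(3S)-6-methyl-3-{[(2Z)-2-methylbut-2-enoyl]oxy}hepta-1,5-dien-2-yl]-7-oxabicyclo[4.1.0]heptane-2,3-diyl bis[(2Z)-2-methylbut-2-enoate]
Conditions: second-generation Grubbs catalyst (5 mol %), 2-methyl-2-butene (excess), CH2Cl2, 40 °C
Reagents that add atoms: 2-methyl-2-butene, CC=C(C)C
Why: Cross-metathesis of the only monosubstituted alkene with excess 2-methyl-2-butene should install the prenyl terminus, the hindered 1,1-disubstituted alkene and the trisubstituted conjugated esters being inert to the ruthenium carbene.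

Step 16
Reactants: 20 prenyl compound
Product: 21 (1S,2S,3R,4R,6S)-4-[(3S)-4-[(2R)-3,3-dimethyloxiran-2-yl]-3-{[(2Z)-2-methylbut-2-enoyl]oxy}but-1-en-2-yl]-1-methyl-7-oxabicyclo[4.1.0]heptane-2,3-diyl bis[(2Z)-2-methylbut-2-enoate]
Conditions: D-fructose-derived Shi ketone (30 mol %), Oxone (2KHSO5·KHSO4·K2SO4), K2CO3, Bu4NHSO4, MeCN/CH2(OMe)2/aq. Na2B4O7 buffer, 0 °C
Reagents that add atoms: potassium peroxymonosulfate (active part of Oxone), [K+].[O-]S(=O)(=O)OO
Why: Shi epoxidation of the remaining electron-rich trisubstituted alkene under reagent control (D-series catalyst) should give the (R)-oxirane, leaving the deactivated exocyclic methylene and the angelates untouched.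

Compound list
1 | dimethyl (4S,5S)-2,2-dimethyl-1,3-dioxolane-4,5-dicarboxylate | COC(=O)[C@H]1OC(C)(C)O[C@@H]1C(=O)OC | starting material
2 | (4S,5S)-N4,N5-dimethoxy-N4,N5,2,2-tetramethyl-1,3-dioxolane-4,5-dicarboxamide | CON(C)C(=O)[C@H]1OC(C)(C)O[C@@H]1C(=O)N(C)OC | intermediate
3 | (4S,5S)-5-acetyl-N-methoxy-N,2,2-trimethyl-1,3-dioxolane-4-carboxamide | CC(=O)[C@H]1OC(C)(C)O[C@@H]1C(=O)N(C)OC | intermediate
4 | (4S,5S)-5-(2-hydroxybut-3-en-2-yl)-N-methoxy-N,2,2-trimethyl-1,3-dioxolane-4-carboxamide (both carbinol epimers) | C=CC(C)(O)[C@H]1OC(C)(C)O[C@@H]1C(=O)N(C)OC | intermediate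
5 | (4S,5S)-5-(2-hydroxybut-3-en-2-yl)-2,2-dimethyl-1,3-dioxolane-4-carbaldehyde (both carbinol epimers) | C=CC(C)(O)[C@H]1OC(C)(C)O[C@@H]1C=O | intermediate
6 | ethyl (triphenyl-λ5-phosphanylidene)acetate | CCOC(=O)C=P(c1ccccc1)(c1ccccc1)c1ccccc1 | starting material
7 | (iodomethyl)trimethylsilane | C[Si](C)(C)CI | starting material
8 | [1-ethoxy-1-oxo-3-(trimethylsilyl)propan-2-yl]triphenylphosphonium iodide (racemic) | CCOC(=O)C(C[Si](C)(C)C)[P+](c1ccccc1)(c1ccccc1)c1ccccc1.[I-] | intermediate
9 | ethyl 2-(triphenyl-λ5-phosphanylidene)-3-(trimethylsilyl)propanoate | CCOC(=O)C(C[Si](C)(C)C)=P(c1ccccc1)(c1ccccc1)c1ccccc1 | intermediate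
10 | ethyl (2Z)-3-[(4R,5S)-5-(2-hydroxybut-3-en-2-yl)-2,2-dimethyl-1,3-dioxolan-4-yl]-2-[(trimethylsilyl)methyl]prop-2-enoate (both carbinol epimers) | C=CC(C)(O)[C@H]1OC(C)(C)O[C@@H]1/C=C(\C[Si](C)(C)C)C(=O)OCC | intermediate
11 | (2Z)-3-[(4R,5S)-5-(2-hydroxybut-3-en-2-yl)-2,2-dimethyl-1,3-dioxolan-4-yl]-2-[(trimethylsilyl)methyl]prop-2-en-1-ol (both carbinol epimers) | C=CC(C)(O)[C@H]1OC(C)(C)O[C@@H]1/C=C(\C[Si](C)(C)C)CO | intermediate
12 | 2-[(3aR,4R,7aR)-2,2,7-trimethyl-3a,4,5,7a-tetrahydro-1,3-benzodioxol-4-yl]prop-2-en-1-ol | C=C(CO)[C@H]2CC=C(C)[C@H]1OC(C)(C)O[C@@H]12 | intermediate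
13 | 2-[(3aR,4R,7aR)-2,2,7-trimethyl-3a,4,5,7a-tetrahydro-1,3-benzodioxol-4-yl]prop-2-enal | C=C(C=O)[C@H]2CC=C(C)[C@H]1OC(C)(C)O[C@@H]12 | intermediate
14 | (3S)-2-[(3aR,4R,7aR)-2,2,7-trimethyl-3a,4,5,7a-tetrahydro-1,3-benzodioxol-4-yl]hexa-1,5-dien-3-ol | C=CC[C@H](O)C(=C)[C@H]2CC=C(C)[C@H]1OC(C)(C)O[C@@H]12 | intermediate
15 | angelic anhydride, (2Z)-2-methylbut-2-enoic anhydride | C/C=C(/C)C(=O)OC(=O)/C(C)=C\C | starting material
16 | (3S)-2-[(3aR,4R,7aR)-2,2,7-trimethyl-3a,4,5,7a-tetrahydro-1,3-benzodioxol-4-yl]hexa-1,5-dien-3-yl (2Z)-2-methylbut-2-enoate | C=CC[C@H](OC(=O)/C(C)=C\C)C(=C)[C@H]2CC=C(C)[C@H]1OC(C)(C)O[C@@H]12 | intermediate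
17 | (3S)-2-[(1R,5R,6R)-5,6-dihydroxy-4-methylcyclohex-3-en-1-yl]hexa-1,5-dien-3-yl (2Z)-2-methylbut-2-enoate | C=CC[C@H](OC(=O)/C(C)=C\C)C(=C)[C@H]1CC=C(C)[C@@H](O)[C@@H]1O | intermediate
18 | (3S)-2-[(1R,5R,6R)-4-methyl-5,6-bis{[(2Z)-2-methylbut-2-enoyl]oxy}cyclohex-3-en-1-yl]hexa-1,5-dien-3-yl (2Z)-2-methylbut-2-enoate | C=CC[C@H](OC(=O)/C(C)=C\C)C(=C)[C@H]1CC=C(C)[C@@H](OC(=O)/C(C)=C\C)[C@@H]1OC(=O)/C(C)=C\C | intermediate
19 | (1S,2S,3R,4R,6S)-1-methyl-4-[(3S)-3-{[(2Z)-2-methylbut-2-enoyl]oxy}hexa-1,5-dien-2-yl]-7-oxabicyclo[4.1.0]heptane-2,3-diyl bis[(2Z)-2-methylbut-2-enoate] | C=CC[C@H](OC(=O)/C(C)=C\C)C(=C)[C@H]1C[C@@H]2O[C@]2(C)[C@@H](OC(=O)/C(C)=C\C)[C@@H]1OC(=O)/C(C)=C\C | intermediate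
20 | (1S,2S,3R,4R,6S)-1-methyl-4-[(3S)-6-methyl-3-{[(2Z)-2-methylbut-2-enoyl]oxy}hepta-1,5-dien-2-yl]-7-oxabicyclo[4.1.0]heptane-2,3-diyl bis[(2Z)-2-methylbut-2-enoate] | CC(C)=CC[C@H](OC(=O)/C(C)=C\C)C(=C)[C@H]1C[C@@H]2O[C@]2(C)[C@@H](OC(=O)/C(C)=C\C)[C@@H]1OC(=O)/C(C)=C\C | intermediate
21 | (1S,2S,3R,4R,6S)-4-[(3S)-4-[(2R)-3,3-dimethyloxiran-2-yl]-3-{[(2Z)-2-methylbut-2-enoyl]oxy}but-1-en-2-yl]-1-methyl-7-oxabicyclo[4.1.0]heptane-2,3-diyl bis[(2Z)-2-methylbut-2-enoate] | CC1(C)O[C@@H]1C[C@H](OC(=O)/C(C)=C\C)C(=C)[C@H]1C[C@@H]2O[C@]2(C)[C@@H](OC(=O)/C(C)=C\C)[C@@H]1OC(=O)/C(C)=C\C | target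

Total step count: 16. Longest linear sequence: 15 steps (1 to 21 through steps 1–4 and 6–16; step 5 is a one-step side branch).

Steps most likely to fail

Step 8. After ionisation, the tertiary allyl cation may lose a proton to a 1,3-diene or undergo a 1,2-hydride shift from the neighbouring dioxolane carbon, or the allylsilane may be protodesilylated, all before the ring closes. The fallback sets out from 3 and returns at 12. Wittig methylenation of 3 (Ph3P=CH2, THF) should give the isopropenyl Weinreb amide F1, i-Bu2AlH reduction the aldehyde F2, and a Wittig reaction with 6 the (E)-enoate F3. Anti-selective conjugate addition of an allylcopper reagent (CH2=CHCH2MgBr, CuBr·SMe2, Me3SiCl, THF, −78 °C), controlled by the γ-oxygen of the dioxolane, should give the β-allyl ester F4 with the ring CH configuration already in place. α-Methylenation (LiN(i-Pr)2, then Eschenmoser's salt; MeI; DBU) should give the α-methylene ester F5, and i-Bu2AlH the triene alcohol F6. Ring-closing metathesis (second-generation Grubbs catalyst, CH2Cl2, 40 °C) between the isopropenyl and allyl groups should then give 12. In this contingency the ring is closed at the trisubstituted alkene, and the ring CH centre comes from substrate-controlled cuprate addition.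

Step 14. Reagent control may be eroded by the substrate (poor facial selectivity), and oxygen transfer to an alkene deactivated by its allylic ester may be slow enough for the 1,1-disubstituted alkene to compete. The fallback sets out from 17 and returns at 19. MnO2 (CH2Cl2) should oxidise only the ring allylic alcohol of 17, giving the carvone-type hydroxy enone F7. Weitz–Scheffer epoxidation (H2O2, cat. NaOH, MeOH, 0 °C) should deliver the oxirane by axial attack anti to the side chain, which is the required face, giving the epoxy ketone F8. Hydroxyl-directed reduction (Me4NBH(OAc)3, MeCN/AcOH, −20 °C) should give the trans epoxy diol F9. Twofold acylation of F9 with 15 (LiN(SiMe3)2, THF, −78 °C, kept cold to suppress epoxide migration) rejoins the route at 19.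

Step 13. Acylation of the hindered second ring hydroxyl may stay incomplete, and surplus amide base may deprotonate an angelate at its γ-position and so scramble its geometry (Z to E) or deconjugate it. The fallback sets out from 17 and returns at 18. Steglich esterification of 17 with 2-[bis(2,2,2-trifluoroethoxy)phosphoryl]propanoic acid (DCC, DMAP, CH2Cl2) should give the bis(phosphonopropanoate) F10. A twofold Still–Gennari olefination with acetaldehyde (KN(SiMe3)2, 18-crown-6, THF, −78 °C) should then build both ring (Z)-2-methylbut-2-enoates on the substrate, giving 18.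

Further compounds
F1 | step 8 | (4S,5R)-N-methoxy-N,2,2-trimethyl-5-(prop-1-en-2-yl)-1,3-dioxolane-4-carboxamide | C=C(C)[C@H]1OC(C)(C)O[C@@H]1C(=O)N(C)OC
F2 | step 8 | (4S,5R)-2,2-dimethyl-5-(prop-1-en-2-yl)-1,3-dioxolane-4-carbaldehyde | C=C(C)[C@H]1OC(C)(C)O[C@@H]1C=O
F3 | step 8 | ethyl (2E)-3-[(4R,5R)-2,2-dimethyl-5-(prop-1-en-2-yl)-1,3-dioxolan-4-yl]prop-2-enoate | C=C(C)[C@H]1OC(C)(C)O[C@@H]1/C=C/C(=O)OCC
F4 | step 8 | ethyl (3R)-3-[(4R,5R)-2,2-dimethyl-5-(prop-1-en-2-yl)-1,3-dioxolan-4-yl]hex-5-enoate | C=C(C)[C@H]1OC(C)(C)O[C@@H]1[C@H](CC=C)CC(=O)OCC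
F5 | step 8 | ethyl (3R)-3-[(4R,5R)-2,2-dimethyl-5-(prop-1-en-2-yl)-1,3-dioxolan-4-yl]-2-methylidenehex-5-enoate | C=C(C)[C@H]1OC(C)(C)O[C@@H]1[C@H](CC=C)C(=C)C(=O)OCC
F6 | step 8 | (3R)-3-[(4R,5R)-2,2-dimethyl-5-(prop-1-en-2-yl)-1,3-dioxolan-4-yl]-2-methylidenehex-5-en-1-ol | C=C(C)[C@H]1OC(C)(C)O[C@@H]1[C@H](CC=C)C(=C)CO
F7 | step 14 | (3S)-2-[(1R,6R)-6-hydroxy-4-methyl-5-oxocyclohex-3-en-1-yl]hexa-1,5-dien-3-yl (2Z)-2-methylbut-2-enoate | C=CC[C@H](OC(=O)/C(C)=C\C)C(=C)[C@H]1CC=C(C)C(=O)[C@@H]1O
F8 | step 14 | (3S)-2-[(1S,3R,4R,6S)-4-hydroxy-6-methyl-5-oxo-7-oxabicyclo[4.1.0]heptan-3-yl]hexa-1,5-dien-3-yl (2Z)-2-methylbut-2-enoate | C=CC[C@H](OC(=O)/C(C)=C\C)C(=C)[C@H]1C[C@@H]2O[C@]2(C)C(=O)[C@@H]1O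
F9 | step 14 | (3S)-2-[(1S,3R,4R,5S,6R)-4,5-dihydroxy-6-methyl-7-oxabicyclo[4.1.0]heptan-3-yl]hexa-1,5-dien-3-yl (2Z)-2-methylbut-2-enoate | C=CC[C@H](OC(=O)/C(C)=C\C)C(=C)[C@H]1C[C@@H]2O[C@]2(C)[C@@H](O)[C@@H]1O
F10 | step 13 | (3S)-2-[(1R,5R,6R)-5,6-bis({2-[bis(2,2,2-trifluoroethoxy)phosphoryl]propanoyl}oxy)-4-methylcyclohex-3-en-1-yl]hexa-1,5-dien-3-yl (2Z)-2-methylbut-2-enoate (epimers at the phosphonate-bearing carbons) | C=CC[C@H](OC(=O)/C(C)=C\C)C(=C)[C@H]1CC=C(C)[C@@H](OC(=O)C(C)P(=O)(OCC(F)(F)F)OCC(F)(F)F)[C@@H]1OC(=O)C(C)P(=O)(OCC(F)(F)F)OCC(F)(F)F
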